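**Plan**

- Numbering: ring B from the ester carbon (C1 CO2Me, C2 OMe, C3 Me, C4 O-acyl, C5 Me, C6 Me); ring A primed (C1' carboxyl carbon, C2'/C4' OH, C3' CHO, C5'/C6' Me).
- Retrosynthetic cuts, in order: the C3'–CHO bond (C3' is the only aromatic C–H of the depside and lies between two hydroxyls); the depside C4–O–C(=O) ester bond; then ring B in one operation at C1–C6, C1–C2, C3–C4 and C4–C5.
- Enabling feature: ring B is a hexasubstituted benzene whose C4 oxygen is meta to the C2 methoxy, with the ester on C1 between them. A vinylketene carrying the ester (C4, C1, C6, C5) and an alkoxyalkyne (C3, C2) give exactly this resorcinol monoether pattern.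
- Forward: ring B is made by a photo-Wolff/[2+2]/4π/6π cascade from a diazo keto ester and 1-methoxypropyne. Ring A is bought as 4,5-dimethylresorcinol and given its carboxyl carbon by formylation and oxidation. The rings are joined by esterification, debenzylated, and formylated last.
- Stereochemistry: the target has no stereocentre and no stereogenic double bond. The E-alkene of tiglic acid is carried into the key step and disappears on aromatisation.

Key step: step 4

Assumption: the target is achiral, so no enantiocontrol is needed; 4,5-dimethylresorcinol and potassium methyl malonate are taken as catalogue chemicals.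

**Route**

Step 1
Reactants: 1 tiglic acid; 2 potassium methyl malonate
Product: 4 methyl (E)-4-methyl-3-oxohex-4-enoate, via tigloyl imidazolide 3 (not isolated)
Conditions: CDI, THF, rt; then 2, MgCl2, Et3N, MeCN, rt; 1 M HCl
Reagents that add atoms: none
Why: Masamune–Brooks homologation, in which the acyl imidazolide C-acylates the magnesium enolate of the malonate half-ester and the adduct decarboxylates on acidic work-up; the trisubstituted enoyl group is a poor Michael acceptor and should survive.

Step 2
Reactants: 4 methyl (E)-4-methyl-3-oxohex-4-enoate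
Product: 5 methyl (E)-2-diazo-4-methyl-3-oxohex-4-enoate
Conditions: p-ABSA, Et3N, MeCN, 0 °C → rt
Reagents that add atoms: 4-acetamidobenzenesulfonyl azide (p-ABSA), CC(=O)Nc1ccc(cc1)S(=O)(=O)N=[N+]=[N-]
Why: Regitz diazo transfer to an active methylene flanked by a ketone and an ester, which needs only an amine base.

Step 3
Reactants: 6 chloroacetaldehyde dimethyl acetal
Product: 8 1-methoxypropyne, via sodium methoxyacetylide 7 (not isolated)
Conditions: NaNH2 (3 equiv), liq. NH3, −33 °C; then MeI, −33 °C; H2O, distillation
Reagents that add atoms: iodomethane, CI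
Why: Sodium amide eliminates methanol and HCl from the chloroacetal to give the alkoxyacetylide, which is C-methylated in ammonia, the standard preparation of 1-alkoxyalk-1-ynes.

Step 4
Reactants: 5 methyl (E)-2-diazo-4-methyl-3-oxohex-4-enoate; 8 1-methoxypropyne
Product: 13 methyl 4-hydroxy-2-methoxy-3,5,6-trimethylbenzoate, via vinylketene 9 (not isolated), via vinylcyclobutenone 10 (not isolated), via dienylketene 11 (not isolated), via cyclohexadienone 12 (not isolated)
Conditions: hν (254 nm, low-pressure Hg, quartz), 8 (2–3 equiv), ClCH2CH2Cl, rt; then 80 °C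
Reagents that add atoms: none
Why: Light expels N2 and the alkenyl group shifts from the ketone carbon to the carbene carbon (photo-Wolff rearrangement, forming C1–C6) to give the ester-substituted vinylketene 9, whose sp carbon is attacked by the methyl-bearing carbon of the ynol ether in a [2+2] cycloaddition (C3–C4 and C1–C2) to give cyclobutenone 10. On warming, 10 opens by 4π electrocyclic cleavage of the original C1–C4 bond to dienylketene 11, which closes ring B by thermal disrotatory 6π electrocyclisation (C4–C5) to cyclohexadienone 12 and enolises to the phenol. The closest known reaction type is the Danheiser benzannulation in its diazo ketone variant with alkoxyalkynes. No stereocentre remains: the centres of 10 and 12 vanish on aromatisation, and E/Z isomerisation of the alkene under light is harmless because C5 becomes aromatic. The step needs migration of the alkenyl group instead of the ester methoxy group, which the much higher migratory aptitude of a ketone substituent secures, and it needs the [2+2] orientation that puts OMe meta to the new hydroxyl, which the polarisation of the ynol ether (nucleophilic at the methyl-bearing carbon) toward the electrophilic ketene carbon secures. It also needs carbon ring closure in place of oxygen closure, which is favoured because the ester carbonyl is a poor heterodiene terminus, the ring opening of 10 is reversible, and only the alkenyl-inward isomer 11 drains irreversibly to the arene.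

Step 5
Reactants: 14 4,5-dimethylresorcinol
Product: 16 2,4-dihydroxy-5,6-dimethylbenzaldehyde, via aryl iminium chloride 15 (not isolated)
Conditions: POCl3, DMF, MeCN, 0 °C → rt; then H2O, 50 °C
Reagents that add atoms: N,N-dimethylformamide, CN(C)C=O; water, O
Why: Vilsmeier–Haack formylation, which should attack C6 of the resorcinol (para to one hydroxyl, ortho to the other) in preference to the position between the hydroxyls, as it does with resorcinol and orcinol.

Step 6
Reactants: 16 2,4-dihydroxy-5,6-dimethylbenzaldehyde
Product: 17 2,4-bis(benzyloxy)-5,6-dimethylbenzaldehyde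
Conditions: BnBr, K2CO3, DMF, 60 °C
Reagents that add atoms: benzyl bromide, BrCc1ccccc1
Why: Williamson etherification; warming in DMF should also alkylate the hydroxyl that is hydrogen-bonded to the aldehyde.

Step 7
Reactants: 17 2,4-bis(benzyloxy)-5,6-dimethylbenzaldehyde
Product: 18 2,4-bis(benzyloxy)-5,6-dimethylbenzoic acid
Conditions: NaClO2, NaH2PO4, 2-methylbut-2-ene, t-BuOH/H2O, rt
Reagents that add atoms: sodium chlorite, [Na+].[O-]Cl=O
Why: Pinnick oxidation; the alkene scavenges hypochlorous acid, so the electron-rich ring and the benzyl ethers should be untouched.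

Step 8
Reactants: 18 2,4-bis(benzyloxy)-5,6-dimethylbenzoic acid; 13 methyl 4-hydroxy-2-methoxy-3,5,6-trimethylbenzoate
Product: 20 methyl 4-{[2,4-bis(benzyloxy)-5,6-dimethylbenzoyl]oxy}-2-methoxy-3,5,6-trimethylbenzoate, via mixed trifluoroacetic anhydride 19 (not isolated)
Conditions: (CF3CO)2O, toluene, rt
Reagents that add atoms: none
Why: Trifluoroacetic anhydride esterification, in which a di-ortho-substituted electron-rich benzoic acid ionises from its mixed anhydride to a small acylium ion that can acylate a 2,6-disubstituted phenol; this is the established answer for mesitoate-type esters and for depsides from O-benzylated acids.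

Step 9
Reactants: 20 methyl 4-{[2,4-bis(benzyloxy)-5,6-dimethylbenzoyl]oxy}-2-methoxy-3,5,6-trimethylbenzoate
Product: 21 methyl 4-[(2,4-dihydroxy-5,6-dimethylbenzoyl)oxy]-2-methoxy-3,5,6-trimethylbenzoate
Conditions: H2 (1 atm), 10% Pd/C, EtOAc, rt
Reagents that add atoms: none
Why: Catalytic hydrogenolysis of benzyl aryl ethers, to which the aryl ester, methyl ester and methyl ether are inert; it is placed before the formylation so that no aldehyde is exposed to hydrogen.

Step 10
Reactants: 21 methyl 4-[(2,4-dihydroxy-5,6-dimethylbenzoyl)oxy]-2-methoxy-3,5,6-trimethylbenzoate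
Product: 23 methyl 4-[(3-formyl-2,4-dihydroxy-5,6-dimethylbenzoyl)oxy]-2-methoxy-3,5,6-trimethylbenzoate, via aryl chloromethyl methyl ether 22 (not isolated)
Conditions: Cl2CHOMe, TiCl4, CH2Cl2, −78 → 0 °C; then 1 M HCl
Reagents that add atoms: dichloromethyl methyl ether, COC(Cl)Cl; water, O
Why: Rieche formylation, a titanium-phenoxide-directed electrophilic substitution at C3', which is the only aromatic C–H in the molecule and is activated by both flanking hydroxyls; ring B is fully substituted, so no regiochemical alternative exists, and the chloro ether is hydrolysed on acidic work-up.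

**Compound list**

1 | tiglic acid, (E)-2-methylbut-2-enoic acid | C/C=C(\C)C(=O)O | starting material
2 | potassium methyl malonate (potassium 3-methoxy-3-oxopropanoate) | COC(=O)CC(=O)[O-].[K+] | starting material
3 | (E)-1-(1H-imidazol-1-yl)-2-methylbut-2-en-1-one (tigloyl imidazolide) | C/C=C(\C)C(=O)n1ccnc1 | intermediate
4 | methyl (E)-4-methyl-3-oxohex-4-enoate | COC(=O)CC(=O)/C(C)=C/C | intermediate
5 | methyl (E)-2-diazo-4-methyl-3-oxohex-4-enoate | COC(=O)C(=[N+]=[N-])C(=O)/C(C)=C/C | intermediate
6 | chloroacetaldehyde dimethyl acetal (2-chloro-1,1-dimethoxyethane) | COC(CCl)OC | starting material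
7 | sodium methoxyacetylide | COC#[C-].[Na+] | intermediate
8 | 1-methoxypropyne | CC#COC | intermediate
9 | methyl (E)-3-methyl-2-(oxomethylidene)pent-3-enoate (vinylketene) | COC(=O)C(=C=O)/C(C)=C/C | intermediate
10 | methyl 1-[(E)-but-2-en-2-yl]-2-methoxy-3-methyl-4-oxocyclobut-2-ene-1-carboxylate, racemic (vinylcyclobutenone) | COC(=O)C1(/C(C)=C/C)C(OC)=C(C)C1=O | intermediate
11 | methyl (2Z)-2-[(2E)-but-2-en-2-yl]-3-methoxy-4-methyl-5-oxopenta-2,4-dienoate (dienylketene) | O=C=C(C)/C(OC)=C(C(=O)OC)\C(C)=C\C | intermediate
12 | methyl 6-methoxy-2,3,5-trimethyl-4-oxocyclohexa-1,5-diene-1-carboxylate, racemic (cyclohexadienone) | COC(=O)C1=C(C)C(C)C(=O)C(C)=C1OC | intermediate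
13 | methyl 4-hydroxy-2-methoxy-3,5,6-trimethylbenzoate | COC(=O)c1c(C)c(C)c(O)c(C)c1OC | intermediate
14 | 4,5-dimethylresorcinol (4,5-dimethylbenzene-1,3-diol) | Cc1cc(O)cc(O)c1C | starting material
15 | N-[(2,4-dihydroxy-5,6-dimethylphenyl)methylidene]-N-methylmethanaminium chloride (aryl iminium chloride) | C[N+](C)=Cc1c(O)cc(O)c(C)c1C.[Cl-] | intermediate
16 | 2,4-dihydroxy-5,6-dimethylbenzaldehyde | O=Cc1c(O)cc(O)c(C)c1C | intermediate
17 | 2,4-bis(benzyloxy)-5,6-dimethylbenzaldehyde | O=Cc1c(OCc2ccccc2)cc(OCc2ccccc2)c(C)c1C | intermediate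
18 | 2,4-bis(benzyloxy)-5,6-dimethylbenzoic acid | OC(=O)c1c(OCc2ccccc2)cc(OCc2ccccc2)c(C)c1C | intermediate
19 | 2,4-bis(benzyloxy)-5,6-dimethylbenzoic trifluoroacetic anhydride | O=C(OC(=O)C(F)(F)F)c1c(OCc2ccccc2)cc(OCc2ccccc2)c(C)c1C | intermediate
20 | methyl 4-{[2,4-bis(benzyloxy)-5,6-dimethylbenzoyl]oxy}-2-methoxy-3,5,6-trimethylbenzoate | COC(=O)c1c(C)c(C)c(OC(=O)c2c(C)c(C)c(OCc3ccccc3)cc2OCc2ccccc2)c(C)c1OC | intermediate
21 | methyl 4-[(2,4-dihydroxy-5,6-dimethylbenzoyl)oxy]-2-methoxy-3,5,6-trimethylbenzoate | COC(=O)c1c(C)c(C)c(OC(=O)c2c(C)c(C)c(O)cc2O)c(C)c1OC | intermediate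
22 | methyl 4-({3-[chloro(methoxy)methyl]-2,4-dihydroxy-5,6-dimethylbenzoyl}oxy)-2-methoxy-3,5,6-trimethylbenzoate, racemic | COC(Cl)c1c(O)c(C)c(C)c(C(=O)Oc2c(C)c(C)c(C(=O)OC)c(OC)c2C)c1O | intermediate
23 | methyl 4-[(3-formyl-2,4-dihydroxy-5,6-dimethylbenzoyl)oxy]-2-methoxy-3,5,6-trimethylbenzoate | COC(=O)c1c(C)c(C)c(OC(=O)c2c(C)c(C)c(O)c(C=O)c2O)c(C)c1OC | target

**Step count**

Total: 10 steps. Longest linear sequence: 6 steps (1, 2, 4, 8, 9, 10 from tiglic acid; equally 5, 6, 7, 8, 9, 10 from 4,5-dimethylresorcinol).

**Steps most likely to fail**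

Step 4. The ester-bearing ketene may be diverted before ring B closes: the ynol ether may add across the acylketene unit in a hetero-[4+2] sense, the opened cyclobutenone may close through the ester oxygen, or the ketene may dimerise or acylate the product phenol. The fallback takes the ester out of the pericyclic step and sets out from 1. Oxalyl chloride with catalytic DMF gives (E)-2-methylbut-2-enoyl chloride F1, and excess diazomethane in ether gives (E)-1-diazo-3-methylpent-3-en-2-one F2, the parent substrate class of this benzannulation. Irradiation of F2 with 8 followed by heating should give 3-methoxy-2,5,6-trimethylphenol F3 through the same set of ring bonds. Rieche formylation at its single free position, para to the hydroxyl, gives 4-hydroxy-2-methoxy-3,5,6-trimethylbenzaldehyde F4. Pinnick oxidation gives 4-hydroxy-2-methoxy-3,5,6-trimethylbenzoic acid F5, and MeI with KHCO3 in DMF alkylates only the carboxylate, which comes back to the route at 13.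

Step 10. Under the Lewis acid the depside ester may be cleaved or the acyl group may migrate, and substitution between two chelated hydroxyls may stall. The fallback formylates ring A before the rings are joined and sets out from 18. Hydrogenolysis gives 2,4-dihydroxy-5,6-dimethylbenzoic acid F6, and BnBr with KHCO3 in DMF gives benzyl 2,4-dihydroxy-5,6-dimethylbenzoate F7. Rieche formylation at the only free position gives benzyl 3-formyl-2,4-dihydroxy-5,6-dimethylbenzoate F8, and brief hydrogenolysis gives 3-formyl-2,4-dihydroxy-5,6-dimethylbenzoic acid F9, whose two hydroxyls are tied up in hydrogen bonds to carbonyl groups. DCC-mediated esterification of F9 with 13 in toluene then comes back to the route at 23.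

Step 8. Acyl transfer between a di-ortho-substituted acid and a di-ortho-substituted phenol may be slow, which leaves time for acid-induced loss of the ortho benzyl ether. The fallback changes from acid-mediated acylium transfer to acyl substitution in basic medium and sets out from 18. Oxalyl chloride with catalytic DMF gives 2,4-bis(benzyloxy)-5,6-dimethylbenzoyl chloride F10, which is heated with 13, Et3N and DMAP in toluene at 80 °C and comes back to the route at 20.

**Further compounds**

F1 | step 4 | (E)-2-methylbut-2-enoyl chloride | C/C=C(\C)C(=O)Cl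
F2 | step 4 | (E)-1-diazo-3-methylpent-3-en-2-one | C/C=C(\C)C(=O)C=[N+]=[N-]
F3 | step 4 | 3-methoxy-2,5,6-trimethylphenol | COc1cc(C)c(C)c(O)c1C
F4 | step 4 | 4-hydroxy-2-methoxy-3,5,6-trimethylbenzaldehyde | COc1c(C=O)c(C)c(C)c(O)c1C
F5 | step 4 | 4-hydroxy-2-methoxy-3,5,6-trimethylbenzoic acid | COc1c(C(=O)O)c(C)c(C)c(O)c1C
F6 | step 10 | 2,4-dihydroxy-5,6-dimethylbenzoic acid | OC(=O)c1c(O)cc(O)c(C)c1C
F7 | step 10 | benzyl 2,4-dihydroxy-5,6-dimethylbenzoate | O=C(OCc1ccccc1)c1c(O)cc(O)c(C)c1C
F8 | step 10 | benzyl 3-formyl-2,4-dihydroxy-5,6-dimethylbenzoate | O=Cc1c(O)c(C)c(C)c(C(=O)OCc2ccccc2)c1O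
F9 | step 10 | 3-formyl-2,4-dihydroxy-5,6-dimethylbenzoic acid | O=Cc1c(O)c(C)c(C)c(C(=O)O)c1O
F10 | step 8 | 2,4-bis(benzyloxy)-5,6-dimethylbenzoyl chloride | O=C(Cl)c1c(OCc2ccccc2)cc(OCc2ccccc2)c(C)c1C
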